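In the autumn flask far more substrate has disappeared than product has appeared: at 1.67 d substrate reads 0.5% and product 33.6%, and product then stays flat up to 8.00 d. In the spring run product lags behind the substrate, so I read the missing 65.1% of the autumn charge as an unseen intermediate.

common to all: free catalyst 40 µM

| flask | substrate | temperature | remark | time |
|---|---|---|---|---|
| autumn | 20 mM | 25 °C | the very flask that is asked about, followed so far |  |
| spring | 30 mM | 10 °C | run made earlier |  |
| flask | 20 mM | 25 °C |  | 8.0 d |

autumn run (percent of the substrate charged)

| time / d | product / % | substrate / % |
|---|---|---|
| 0.625 | 26.0 | 3.2 |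
| 1.04 | 32.0 | 0.7 |
| 1.67 | 33.6 | 0.5 |
| 2.50 | 34.1 | 0.1 |
| 3.00 | 33.9 | 0 |
| 5.00 | 34.2 | 0.3 |
| 8.00 | 34.4 | 0.5 |

spring run (percent of the substrate charged)

| time / h | product / % | substrate / % |
|---|---|---|
| 3.00 | 0 | 89.2 |
| 8.00 | 1.5 | 73.9 |
| 12.0 | 3.3 | 63.2 |
| 20.0 | 9.4 | 47.3 |
| 30.0 | 15.7 | 32.2 |
| 40.0 | 21.4 | 21.6 |
| 48.0 | 24.6 | 16.0 |

(scatter of a reading: 0.5 percentage points)

- south-west: at 8.0 d raise the temperature by 10 K, then wait 15 d
- north-west: at 8.0 d add free catalyst, 50.0% of the amount charged, then wait 15 d
- north-east: at 8.0 d take out 90% of the product then present, then wait 15 d
- south: change nothing and wait 15 d more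

- product taken out counts as made
- what was read earlier has a scatter of 0.5 percentage points, one standard deviation
- additions bring no volume worth counting

1. product, in percent of the substrate first charged, at 8.0 d
2. which option adds most product ("none" when 2 percentage points or less is all one gets) (south-west / north-west / north-east / south / none)
3. product present, with what was taken out counted in, in percent of the substrate first charged, after north-east
4. product present, with what was taken out counted in, in percent of the substrate first charged, after south

One number carries the argument. In the autumn flask, product lies 8.4 percentage points below its last reading at 0.625 d and 2.4 points below it at 1.04 d. Read from these two scattered gaps, it shrinks by a factor e every 0.331 d, and I carry this reading as the closing time of the gap, a rough clock for how long this flask goes on making product. An equilibrium could close a gap the same way, so this stays a judgement.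

Now turn the settings by hand. Time: 8.0 d is 24.1 closing times, and the gap reckoned for then is far below the scatter, so I commit to 34.4% of product, and waiting 15 d more adds nothing worth counting. Heat: a rise of 10 K speeds the catalyst still alive, and after that many closing times I reckon hardly any is. Taking out 90% of the product needs living catalyst to pull the intermediate on, so it meets the same lack. Fresh catalyst starts the count again. The first charge made 34.4% from the whole substrate, so by plain proportion 50.0% more, acting on the 65.1% left, gives about 11 points, against a margin of 2 points. I choose north-west.

The forecast gives 34.2%, chooses north-west, and puts product at 34.3% after north-east and 34.3% after south, reading “the catalyst of the second step dying, with the intermediate left waiting”.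

    free catalyst → spent catalyst (k = 0.00140 /min, Ea = 90.0 kJ/mol)
    free catalyst + intermediate ⇌ free catalyst + product (K = 0.830, k = 32.0 /M/min, Ea = 60.0 kJ/mol, ΔH = −31.0 kJ/mol)
    substrate → intermediate (k = 0.00420 /min, Ea = 89.0 kJ/mol)
    (constants at 25 °C)

The flask gives 34.5% at 8.0 d, and north-west adds most, 6.9 points, while south-west, north-east and south each add 0 points. At 8.00 d this flask holds intermediate at 65.5% beside free catalyst at 0% and spent catalyst at >99.9%. By the autumn reading, 8.00 d is 24.1 closing times, and a neighbour flask charged with 0.068 mM of free catalyst has by then its free catalyst at 0% and its product at 40.9%.

The data are calculated for substances that don't exist, noise included.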